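I wanted to know how much of the electrophile would have reacted after 50 min in two flasks that differ in their charge of nucleophile, and whether the larger charge moves that figure by a real margin.

- theta: electrophile 0.39 M; nucleophile 0.950 equiv; protic impurity 0.0780 M; time 50 min
- delta: electrophile 0.39 M; nucleophile 1.20 equiv; protic impurity 0.0780 M; time 50 min

* part of the electrophile that has reacted at the end, theta
* part of the electrophile that has reacted at the end, delta
* what raising the equivalents of nucleophile from its lowest to its highest value here does to the part of the electrophile that has reacted (changes below 5 percentage points count as none) (it rises / no change / it falls)

    electrophile + nucleophile → acid set free + target (k1 = 0.0210 /M/s)
    nucleophile + acid set free ⇌ protonated nucleophile, settled at all times (K2 = 1660 /M)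
    electrophile + acid set free → side product (k3 = 6.62 × 10⁻⁴ /M/s)
    electrophile + protic impurity → quenched substrate (k4 = 0.173 /M/s)

I reckoned with the part of the electrophile left and not the part made. The protic impurity takes its own charge of electrophile, 20.0% of it, and I saw no doubt about that, since the half-life of electrophile by that step, 0.86 min, is short against the run. Each target also sets acid free, and at the start of theta the balance favours protonated nucleophile over free acid by 620 to one, so I took each electrophile turned into target to cost two nucleophile, one reacted and one protonated. In both flasks that makes nucleophile the limiting reagent. So I expected theta to stop with 32.5% of its electrophile left, and I call this the stall remainder: one, less the impurity's share of the electrophile, less half the equivalents of nucleophile. For delta it came to 20.0%.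

My objection was that the balance runs both ways and leaves some nucleophile free, so the first step creeps on. Past the stall, each extra target leaves two free acid, which pushes free nucleophile down as the creep grows, and the square of the extra target then rises at k1[electrophile][protonated nucleophile]/K2. With stall concentrations that gave 0.0299 M in theta and 0.0263 M in delta, so I committed to 75.2% reacted in theta and 86.7% in delta. A second doubt stayed open: those concentrations fall during the run, and in theta the half-life of acid by the side step, 45 min with electrophile as charged, is close to the run, so I trusted these figures to a few points.

The forecast gave 75% for theta and 85% for delta, and said it rises, holding that “conversion stalls near nucleophile/2 plus a small creep from the salt equilibrium”. On delta my figure stood higher than the forecast's.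

The simulation gave 74.5% for theta and 85.0% for delta, so it rises, by 10 percentage points.

Theta ended with 25% of its electrophile left, 7 points below its stall remainder of 32.5%. A run without the protonation shrank the gap between delta and theta from 10 points to 0.13 points. The same flask as theta with 0.380 equiv of nucleophile has a stall remainder of 61.0%, and it ended with 53.1% of its electrophile left.

(The numbers of this flask come from no measurement; no experiment stands behind them.)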